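(The numbers in the tables were computed for substances that don't exist, and the scatter is random.)

- Follow L. In a closed, stirred flask at constant temperature, L, E and Q were charged, and L and G were read; the new flask lay between beta and alpha in L and shared their E and Q.

| setting | beta | alpha | gamma | flask |
|---|---|---|---|---|
| L | 0.013 M | 0.030 M | 0.020 M | 0.020 M |
| E | 0.022 M | 0.022 M | 0.033 M | 0.0220 M |
| Q | 0.020 M | 0.020 M | 0.020 M | 0.0200 M |
| remark | run made earlier | run made earlier | run made earlier |  |
| time |  |  |  | 50 h |

| run | time / h | G / % | L / % |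
|---|---|---|---|
| beta | 0.417 | 27.9 | 72.5 |
| beta | 2.00 | 36.3 | 60.3 |
| beta | 8.00 | 12.2 | 84.7 |
| beta | 40.0 | 1.1 | 96.7 |
| alpha | 0.417 | 24.5 | 74.7 |
| alpha | 2.00 | 29.3 | 67.2 |
| alpha | 8.00 | 13.0 | 83.8 |
| alpha | 40.0 | 0 | 95.4 |
| gamma | 0.417 | 35.9 | 62.4 |
| gamma | 2.00 | 47.0 | 50.7 |
| gamma | 8.00 | 17.7 | 78.5 |
| gamma | 40.0 | 1.2 | 93.2 |

(readings scatter by 1 percentage point)

1. time up to 50 h at which G stands highest
2. the amount of G, in percent of the L charged, at that time

- a reading or a percentage of G counts all its forms, free or not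

- The beta readings seemed contradictory: L stood at 60.3% after 2.00 h, yet at 96.7% after 40.0 h, so consumed substrate returned in a closed flask.
- L and G summed to 96.6% and 97.8% at those times, so I took G as L held reversibly with E, and the return of L as E being lost elsewhere; gamma, richest in E at 0.033 M, read 47.0% of G after 2.00 h, more than beta or alpha at that time, though its L charge differed from theirs too.
- I therefore carried the fall constant, an apparent first-order constant: the logarithmic slope of G between the readings at 2.00 h and 8.00 h. Beta read 0.182 h⁻¹ and alpha 0.135 h⁻¹, and for the flask I took their mean, 0.159 h⁻¹.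
- Averaging beta and alpha, G gained 0.628 h⁻¹ of the charge over the first 0.417 h, while the fall constant implied a loss of 0.0415 h⁻¹ at its end. The mean net gain between the readings at 0.417 h and 2.00 h then sank to 0.0417 h⁻¹, so I placed the flask's peak between those two times, a little above the 32.8% that beta and alpha averaged at 2.00 h.
- The forecast gave 1.2 h and 35%: “A two-exponential rise and fall therefore peaks near 1.2 h, at about 35%.”
- The flask gave 1.27 h and 35.7%; G stood at 35.3% at 1.02 h and 35.3% at 1.59 h. The fall constant carried the peak to 5.00 h as 19.7%, and the flask held 20.9%.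

    D ⇌ G, rate k1*(cs1 - [G]) while solid is left; crystals form when [G] > cs1 (solubility = 19.0 mM, k = 1.90 min⁻¹)
    L + E ⇌ G (K = 110 M⁻¹, k = 0.880 M⁻¹ min⁻¹)
    E → J (k = 0.00550 min⁻¹)
    E + Q → Z (k = 0.360 M⁻¹ min⁻¹)
    L + E ⇌ X (K = 2100 M⁻¹, k = 0.0280 M⁻¹ min⁻¹)

- For the flask left until 20 h, the fall constant carried the peak to 1.82% of G; the computed flask held 2.17%.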